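**Retrosynthetic overview**
1. The target is read as two 4-aryl-3,4-dihydrocoumarins joined C3–C3': unit A (5,6,7,8-tetraoxygenated, 3,4-cis) and unit B (5,7-dioxygenated, 3',4'-trans). All eight phenols are carried as methyl ethers and freed last.
2. Key disconnection: the pyranone ring of unit B is cut at O1'–C8a' and C4a'–C4'. This leads back to 3,5-dimethoxybenzyne and a cis-β-lactone (oxetan-2-one) that already holds C2', C3', C4', the anisyl group and all of unit A. The aryne is inserted into the benzylic C4'–O bond.
3. Enabling feature: C4' bears a 4-oxygenated phenyl ring, so its C–O bond in the strained lactone can ionise to a p-alkoxybenzyl cation. O1' and C4' stand 1,3 on C2'–C3', which fits the adjacent carbons C8a'/C4a' of the resorcinol ring. The C5' oxygen beside the triple bond sends O to C8a' and C to C4a'.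
4. The β-lactone comes from the ketene of a unit A acetic acid and 4-methoxybenzaldehyde (alkaloid-catalysed [2+2], sets C3'). Unit A comes from an organocatalytic o-quinone methide/Meldrum's acid addition (sets C4), then enolate alkylation and kinetic protonation (cis C3).
5. Order of ring formation: pyranone ring of unit A (step 5), oxetanone (step 9), pyranone ring of unit B (step 10).

Key step: step 10

Remark: unprimed locants belong to unit A and primed locants to unit B (chroman-2-one numbering, also in open precursors); one calibration run settles the choice of squaramide in step 5; the sense of induction in step 9 is assigned by analogy, and the pseudoenantiomeric quinidine-derived catalyst would be used if it were opposite.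

Step 1
Reactants: 1 3,5-dimethoxyphenol
Product: 2 2-bromo-3,5-dimethoxyphenol
Conditions: NBS (1.0 equiv), i-Pr2NH (10 mol %), CH2Cl2, −78 → 0 °C
Reagents that add atoms: N-bromosuccinimide O=C1CCC(=O)N1Br
Why: Amine-catalysed electrophilic ortho-bromination of a phenol, in which the N-bromoamine is hydrogen-bonded to the OH group and delivers bromine to C2 beside it and not to the more hindered C4 between the two methoxy groups.

Step 2
Reactants: 2 2-bromo-3,5-dimethoxyphenol
Product: 5 3,5-dimethoxy-2-(trimethylsilyl)phenyl trifluoromethanesulfonate, via silyl ether 3 (not isolated), via lithium phenolate 4 (not isolated)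
Conditions: (Me3Si)2NH, THF, 70 °C, then evaporation; n-BuLi, THF, −100 → −78 °C; Tf2O, −100 °C → rt
Reagents that add atoms: hexamethyldisilazane C[Si](C)(C)N[Si](C)(C)C; trifluoromethanesulfonic anhydride O=S(=O)(OS(=O)(=O)C(F)(F)F)C(F)(F)F
Why: O-Silylation, bromine–lithium exchange and retro-Brook rearrangement (1,3-shift of silicon from O to C) give phenolate 4, which is triflated, the standard sequence to o-silylaryl triflates.

Step 3
Reactants: 6 1,2,3,4-tetramethoxybenzene
Product: 9 2,3,4,5-tetramethoxyphenol, via aryllithium 7 (not isolated), via boronate 8 (not isolated)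
Conditions: n-BuLi, TMEDA, THF, 0 °C; B(OMe)3, −78 °C → rt; AcOH, 30% aq H2O2, 0 °C → rt
Reagents that add atoms: hydrogen peroxide OO; trimethyl borate COB(OC)OC (its atoms stay only in intermediate 8)
Why: Directed ortho-metalation beside a methoxy group, borylation and oxidation of the aryl–boron bond (boronate hydroxylation) place the phenolic oxygen on one of the two equivalent free positions.

Step 4
Reactants: 9 2,3,4,5-tetramethoxyphenol; 10 4-methoxybenzaldehyde
Product: 11 2,3,4,5-tetramethoxy-6-[(4-methoxyphenyl)(4-methylbenzenesulfonyl)methyl]phenol (racemate)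
Conditions: 4-MeC6H4SO2Na, HCO2H–H2O, rt
Reagents that add atoms: sodium 4-methylbenzenesulfinate Cc1ccc(cc1)S(=O)[O-].[Na+]
Why: Acid-promoted three-component condensation (ortho-hydroxyalkylation of the phenol at its only free ring position, then capture of the benzylic cation by sulfinate) should give a bench-stable o-quinone methide precursor whose stereocentre is erased again in step 5.

Step 5
Reactants: 11 sulfone of step 4; 12 Meldrum's acid (2,2-dimethyl-1,3-dioxane-4,6-dione)
Product: 16 (4R)-5,6,7,8-tetramethoxy-4-(4-methoxyphenyl)chroman-2-one, via o-quinone methide 13 (not isolated), via Michael adduct 14 (not isolated), via carboxylic acid 15 (not isolated)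
Conditions: 3-{[3,5-bis(trifluoromethyl)phenyl]amino}-4-[(6'-methoxycinchonan-9-yl)amino]cyclobut-3-ene-1,2-dione (9-epi squaramide, 5 mol %, quinidine- or quinine-derived as required for (4R)-16), aq NaHCO3, CH2Cl2, rt; then p-TsOH·H2O, toluene, 100 °C
Reagents that add atoms: none
Why: Base-induced 1,4-elimination of sulfinate gives o-quinone methide 13, to which Meldrum's acid adds in a catalytic asymmetric Michael reaction where the bifunctional squaramide binds both partners by hydrogen bonds and exposes one face of the methide carbon (C4 set as R), after which acid closes the lactone with loss of acetone and decarboxylates.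

Step 6
Reactants: 16 (4R)-5,6,7,8-tetramethoxy-4-(4-methoxyphenyl)chroman-2-one; 17 tert-butyl bromoacetate
Product: 19 tert-butyl 2-[(3S,4R)-5,6,7,8-tetramethoxy-4-(4-methoxyphenyl)-2-oxochroman-3-yl]acetate (3,4-trans), via lithium enolate 18 (not isolated)
Conditions: LiN(SiMe3)2, THF, −78 °C; then 17, −78 → −40 °C
Reagents that add atoms: none
Why: Lactone enolate alkylation in which the electrophile approaches the face opposite the C4 aryl group (held pseudoaxial by the peri C5 methoxy group), so the side chain enters trans to it (C3 = S).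

Step 7
Reactants: 19 trans ester of step 6
Product: 21 tert-butyl 2-[(3R,4R)-5,6,7,8-tetramethoxy-4-(4-methoxyphenyl)-2-oxochroman-3-yl]acetate (3,4-cis), via lithium enolate 20 (not isolated)
Conditions: LiN(SiMe3)2, THF, −78 °C; then 2,6-di-tert-butylphenol, −78 °C
Reagents that add atoms: none
Why: Deprotonation–kinetic protonation, in which only the far more acidic aryl-lactone α-proton is removed and the bulky phenol protonates planar enolate 20 from the face opposite the C4 aryl group, leaving H trans and the side chain cis to the aryl group (C3 = R).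

Step 8
Reactants: 21 cis ester of step 7
Product: 22 2-[(3R,4R)-5,6,7,8-tetramethoxy-4-(4-methoxyphenyl)-2-oxochroman-3-yl]acetic acid
Conditions: CF3CO2H, CH2Cl2, 0 °C → rt
Reagents that add atoms: none
Why: Acidolysis of the tert-butyl ester through the tert-butyl cation leaves the aryl lactone, the methyl ethers and both stereocentres untouched.

Step 9
Reactants: 22 acid of step 8; 10 4-methoxybenzaldehyde
Product: 25 (3R,4R)-4-(4-methoxyphenyl)-3-[(3S,4R)-5,6,7,8-tetramethoxy-4-(4-methoxyphenyl)-2-oxochroman-3-yl]oxetan-2-one, via acid chloride 23 (not isolated), via ketene 24 (not isolated)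
Conditions: (COCl)2, cat DMF, CH2Cl2, 0 °C → rt, evaporation; then 10, O-trimethylsilylquinine (15 mol %), LiClO4, i-Pr2NEt, CH2Cl2–Et2O, −78 °C
Reagents that add atoms: oxalyl chloride ClC(=O)C(=O)Cl (its chlorine stays only in intermediate 23)
Why: Dehydrohalogenation of 23 gives ketene 24, which enters a cinchona alkaloid/LiClO4-catalysed asymmetric ketene–aldehyde [2+2] cycloaddition in which the alkaloid-bound enolate adds to the lithium-activated aldehyde through a closed transition state that fixes C3' (oxetanone C3 = R) under catalyst control and gives the cis lactone, with ring closure on the acylammonium so fast that no free alkoxide can transacylate onto the aryl lactone.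

Step 10
Reactants: 25 β-lactone of step 9; 5 3,5-dimethoxy-2-(trimethylsilyl)phenyl trifluoromethanesulfonate
Product: 28 (3S,4R)-3-[(3S,4S)-5,7-dimethoxy-4-(4-methoxyphenyl)-2-oxochroman-3-yl]-5,6,7,8-tetramethoxy-4-(4-methoxyphenyl)chroman-2-one, via aryne 26 (not isolated), via zwitterion 27 (not isolated)
Conditions: Bu4N[Ph3SiF2] (3 equiv), 5 (2.5 equiv, added over 4 h), THF–toluene, 0 → 25 °C
Reagents that add atoms: none
Why: Proposed new method: the carbonyl oxygen of β-lactone 25, made carboxylate-like because ring strain and the 4-methoxyphenyl group let the benzylic C4'–O bond ionise as it attacks, adds to aryne 26 at the carbon remote from the neighbouring methoxy group, and the opened zwitterion 27 (aryl anion beside OMe, p-methoxybenzyl cation) collapses by C–C bond formation, so that the aryne is inserted into the C4'–O bond. The closest known reaction types are the insertion of arynes into the benzylic C–O bond of aryl epoxides to give 2,3-dihydrobenzofurans and the insertion of arynes into the C=O bond of electron-rich aromatic aldehydes. The pyranone ring of unit B closes by cation–anion recombination in a 6-exo-trig sense (the quinoid C4'–aryl π bond lies outside the new ring) after the O1'–C8a' bond has been made intermolecularly. C4' is set by the untouched C3' stereocentre: allylic 1,3-strain keeps H3' in the plane of the cation, the aryl anion is held on the C2' face through the ester and C3 of unit A covers the other face, so the new bond forms anti to C3 and gives the 3',4'-trans ring, while the original C4' configuration of 25 is erased. The step needs regioselectivity (O to C8a', C to C4a'), secured by the methoxy group beside the triple bond, which directs nucleophiles to the distal aryne carbon and stabilises the adjacent anion; it also needs ring closure to outrun loss of CO2 from 25, loss of H3' and attack of the anion on the ester carbonyl, for which the strongly stabilised cation, the non-protic medium, low temperature and slow aryne generation are chosen.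

Step 11
Reactants: 28 octamethyl ether of step 10
Product: 29 (3S,4R)-3-[(3S,4S)-5,7-dihydroxy-4-(4-hydroxyphenyl)-2-oxochroman-3-yl]-5,6,7,8-tetrahydroxy-4-(4-hydroxyphenyl)chroman-2-one (CNP0064734.2)
Conditions: BBr3 (20 equiv), CH2Cl2, −78 → 25 °C, under Ar; then MeOH, H2O
Reagents that add atoms: none
Why: Exhaustive Lewis acid-mediated cleavage of the eight aryl methyl ethers touches no stereocentre, and because each polyhydroxyphenyl ring is symmetric about its bond to C4 or C4', any acyl migration between its two ortho oxygens returns the same lactone.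

**Compound list**
1 | 3,5-dimethoxyphenol | COc1cc(O)cc(OC)c1 | starting material
2 | 2-bromo-3,5-dimethoxyphenol | COc1cc(O)c(Br)c(OC)c1 | intermediate
3 | (2-bromo-3,5-dimethoxyphenoxy)trimethylsilane | COc1cc(O[Si](C)(C)C)c(Br)c(OC)c1 | intermediate (not isolated)
4 | lithium 3,5-dimethoxy-2-(trimethylsilyl)phenolate | COc1cc([O-])c([Si](C)(C)C)c(OC)c1.[Li+] | intermediate (not isolated)
5 | 3,5-dimethoxy-2-(trimethylsilyl)phenyl trifluoromethanesulfonate | COc1cc(OS(=O)(=O)C(F)(F)F)c([Si](C)(C)C)c(OC)c1 | intermediate
6 | 1,2,3,4-tetramethoxybenzene | COc1ccc(OC)c(OC)c1OC | starting material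
7 | (2,3,4,5-tetramethoxyphenyl)lithium | [Li]c1cc(OC)c(OC)c(OC)c1OC | intermediate (not isolated)
8 | dimethyl (2,3,4,5-tetramethoxyphenyl)boronate | COB(OC)c1cc(OC)c(OC)c(OC)c1OC | intermediate (not isolated)
9 | 2,3,4,5-tetramethoxyphenol | Oc1cc(OC)c(OC)c(OC)c1OC | intermediate
10 | 4-methoxybenzaldehyde | COc1ccc(C=O)cc1 | starting material
11 | 2,3,4,5-tetramethoxy-6-[(4-methoxyphenyl)(4-methylbenzenesulfonyl)methyl]phenol (racemate) | COc1ccc(cc1)C(c1c(O)c(OC)c(OC)c(OC)c1OC)S(=O)(=O)c1ccc(C)cc1 | intermediate
12 | Meldrum's acid (2,2-dimethyl-1,3-dioxane-4,6-dione) | CC1(C)OC(=O)CC(=O)O1 | starting material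
13 | 2,3,4,5-tetramethoxy-6-(4-methoxybenzylidene)cyclohexa-2,4-dien-1-one (o-quinone methide) | COc1ccc(cc1)C=C1C(=O)C(OC)=C(OC)C(OC)=C1OC | intermediate (not isolated)
14 | 5-[(R)-(2-hydroxy-3,4,5,6-tetramethoxyphenyl)(4-methoxyphenyl)methyl]-2,2-dimethyl-1,3-dioxane-4,6-dione | CC1(C)OC(=O)C(C(=O)O1)[C@H](c1ccc(OC)cc1)c1c(O)c(OC)c(OC)c(OC)c1OC | intermediate (not isolated)
15 | (4R)-5,6,7,8-tetramethoxy-4-(4-methoxyphenyl)-2-oxochromane-3-carboxylic acid (C3 not defined) | O=C1Oc2c(OC)c(OC)c(OC)c(OC)c2[C@@H](c2ccc(OC)cc2)C1C(=O)O | intermediate (not isolated)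
16 | (4R)-5,6,7,8-tetramethoxy-4-(4-methoxyphenyl)chroman-2-one | O=C1Oc2c(OC)c(OC)c(OC)c(OC)c2[C@@H](c2ccc(OC)cc2)C1 | intermediate
17 | tert-butyl bromoacetate | BrCC(=O)OC(C)(C)C | starting material
18 | lithium enolate of 16 | [Li+].[O-]C1Oc2c(OC)c(OC)c(OC)c(OC)c2[C@@H](c2ccc(OC)cc2)C=1 | intermediate (not isolated)
19 | tert-butyl 2-[(3S,4R)-5,6,7,8-tetramethoxy-4-(4-methoxyphenyl)-2-oxochroman-3-yl]acetate (3,4-trans) | O=C1Oc2c(OC)c(OC)c(OC)c(OC)c2[C@@H](c2ccc(OC)cc2)[C@@H]1CC(=O)OC(C)(C)C | intermediate
20 | lithium enolate of 19 | [Li+].[O-]C1Oc2c(OC)c(OC)c(OC)c(OC)c2[C@@H](c2ccc(OC)cc2)C=1CC(=O)OC(C)(C)C | intermediate (not isolated)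
21 | tert-butyl 2-[(3R,4R)-5,6,7,8-tetramethoxy-4-(4-methoxyphenyl)-2-oxochroman-3-yl]acetate (3,4-cis) | O=C1Oc2c(OC)c(OC)c(OC)c(OC)c2[C@@H](c2ccc(OC)cc2)[C@H]1CC(=O)OC(C)(C)C | intermediate
22 | 2-[(3R,4R)-5,6,7,8-tetramethoxy-4-(4-methoxyphenyl)-2-oxochroman-3-yl]acetic acid | O=C1Oc2c(OC)c(OC)c(OC)c(OC)c2[C@@H](c2ccc(OC)cc2)[C@H]1CC(=O)O | intermediate
23 | 2-[(3R,4R)-5,6,7,8-tetramethoxy-4-(4-methoxyphenyl)-2-oxochroman-3-yl]acetyl chloride | O=C1Oc2c(OC)c(OC)c(OC)c(OC)c2[C@@H](c2ccc(OC)cc2)[C@H]1CC(=O)Cl | intermediate (not isolated)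
24 | (3S,4R)-5,6,7,8-tetramethoxy-4-(4-methoxyphenyl)-3-(2-oxoethenyl)chroman-2-one (ketene; geometry as in 22, descriptor changed by priority only) | O=C1Oc2c(OC)c(OC)c(OC)c(OC)c2[C@@H](c2ccc(OC)cc2)[C@H]1C=C=O | intermediate (not isolated)
25 | (3R,4R)-4-(4-methoxyphenyl)-3-[(3S,4R)-5,6,7,8-tetramethoxy-4-(4-methoxyphenyl)-2-oxochroman-3-yl]oxetan-2-one (cis-β-lactone; unit A geometry as in 22) | O=C1Oc2c(OC)c(OC)c(OC)c(OC)c2[C@@H](c2ccc(OC)cc2)[C@H]1[C@H]1C(=O)O[C@H]1c1ccc(OC)cc1 | intermediate
26 | 3,5-dimethoxybenzyne (1,2-didehydro-3,5-dimethoxybenzene) | COC1=CC(OC)=CC#C1 | intermediate (not isolated)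
27 | ring-opened zwitterion: 3,5-dimethoxyphenyl ester of the unit A acid with an aryl anion at C4a' and a 4-methoxybenzyl cation at C4' (C3' as in 25) | O=C1Oc2c(OC)c(OC)c(OC)c(OC)c2[C@@H](c2ccc(OC)cc2)[C@H]1[C@@H](C(=O)Oc1cc(OC)cc(OC)[c-]1)[CH+]c1ccc(OC)cc1 | intermediate (not isolated)
28 | (3S,4R)-3-[(3S,4S)-5,7-dimethoxy-4-(4-methoxyphenyl)-2-oxochroman-3-yl]-5,6,7,8-tetramethoxy-4-(4-methoxyphenyl)chroman-2-one | O=C1Oc2c(OC)c(OC)c(OC)c(OC)c2[C@@H](c2ccc(OC)cc2)[C@H]1[C@H]1C(=O)Oc2cc(OC)cc(OC)c2[C@@H]1c1ccc(OC)cc1 | intermediate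
29 | (3S,4R)-3-[(3S,4S)-5,7-dihydroxy-4-(4-hydroxyphenyl)-2-oxochroman-3-yl]-5,6,7,8-tetrahydroxy-4-(4-hydroxyphenyl)chroman-2-one | O=C1Oc2c(O)c(O)c(O)c(O)c2[C@@H](c2ccc(O)cc2)[C@H]1[C@H]1C(=O)Oc2cc(O)cc(O)c2[C@@H]1c1ccc(O)cc1 | target

**Totals**
Total step count: 11. Longest linear sequence: 9 steps (steps 3 to 11); steps 1 and 2 make the aryne precursor that joins in step 10.

**Steps most likely to fail**

Step 10. The β-lactone may lose CO2 or be opened by fluoride before it meets the aryne. After O-arylation the aryl anion may attack the ester carbonyl (acyl migration), or the cation may lose H3' (elimination to a cinnamate) instead of closing the ring. Fallback with known chemistry, setting out from 25: Friedel–Crafts alkylation of 1,3,5-trimethoxybenzene (all ring positions equivalent) with BF3·OEt2 in CH2Cl2 at −40 °C opens the lactone at the benzylic carbon. The arene should approach the cation anti to C3, as in step 10, and give the trimethoxyphenyl acid F1. Under the BBr3 conditions of step 11 its nine methyl ethers are cleaved and the 2,4,6-trihydroxyphenyl ring lactonises onto the free acid (both ortho hydroxyls give the same ring), so the route is rejoined at 29.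

Step 9. The ammonium enolate may add too slowly to the electron-rich aldehyde, and LiClO4 may ionise or decarboxylate the product lactone. Fallback, setting out from 22: the S-pyridin-2-yl thioester F2 (2,2'-dipyridyl disulfide, PPh3) is converted with LiN(SiMe3)2/Et3SiCl into the silyl ketene acetal F3, the thioester being the most acidic site. A ZnCl2-promoted tandem Mukaiyama aldol–lactonisation with 10 should then give the trans-β-lactone F4. C3' is now set by substrate control (approach anti to the chromanone ring), with diastereomers separated if needed. F4 is submitted to the conditions of step 10, where C4' is planarised, and the route is rejoined at 28.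

Step 5. Facial selectivity may be poor because the methoxy group beside the methide carbon twists the o-quinone methide out of the binding mode of the catalyst. Fallback, setting out from 9: Pechmann condensation with ethyl 3-(4-methoxyphenyl)-3-oxopropanoate (CH3SO3H, rt) should give the 4-aryl coumarin F5. Asymmetric conjugate reduction with copper hydride (Cu(OAc)2, (R)-DTBM-SEGPHOS, (EtO)2MeSiH, t-BuOH, toluene) then sets C4 and rejoins the route at 16.

Further compounds
F1 | step 10 | (2S,3S)-3-(4-methoxyphenyl)-2-[(3S,4R)-5,6,7,8-tetramethoxy-4-(4-methoxyphenyl)-2-oxochroman-3-yl]-3-(2,4,6-trimethoxyphenyl)propanoic acid | O=C1Oc2c(OC)c(OC)c(OC)c(OC)c2[C@@H](c2ccc(OC)cc2)[C@H]1[C@@H](C(=O)O)[C@@H](c1ccc(OC)cc1)c1c(OC)cc(OC)cc1OC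
F2 | step 9 | S-pyridin-2-yl 2-[(3R,4R)-5,6,7,8-tetramethoxy-4-(4-methoxyphenyl)-2-oxochroman-3-yl]ethanethioate | O=C1Oc2c(OC)c(OC)c(OC)c(OC)c2[C@@H](c2ccc(OC)cc2)[C@H]1CC(=O)Sc1ccccn1
F3 | step 9 | (3S,4R)-5,6,7,8-tetramethoxy-4-(4-methoxyphenyl)-3-[2-(pyridin-2-ylsulfanyl)-2-(triethylsilyloxy)ethenyl]chroman-2-one (silyl ketene acetal, double bond geometry not defined) | O=C1Oc2c(OC)c(OC)c(OC)c(OC)c2[C@@H](c2ccc(OC)cc2)[C@H]1C=C(O[Si](CC)(CC)CC)Sc1ccccn1
F4 | step 9 | (3R,4S)-4-(4-methoxyphenyl)-3-[(3S,4R)-5,6,7,8-tetramethoxy-4-(4-methoxyphenyl)-2-oxochroman-3-yl]oxetan-2-one (trans-β-lactone) | O=C1Oc2c(OC)c(OC)c(OC)c(OC)c2[C@@H](c2ccc(OC)cc2)[C@H]1[C@H]1C(=O)O[C@@H]1c1ccc(OC)cc1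
F5 | step 5 | 5,6,7,8-tetramethoxy-4-(4-methoxyphenyl)-2H-chromen-2-one | O=C1C=C(c2ccc(OC)cc2)c2c(OC)c(OC)c(OC)c(OC)c2O1
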